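Readings and results come from a simulation on assumed constants, and the scatter is random.

The question is which flask gives the most product, and how much; these flasks share their starting material, their coupling partner and their reading times, and differ in their catalyst loading.

| setting | summer | midnight | Wednesday's | Sunday's | Friday's | Thursday's | Monday's |
|---|---|---|---|---|---|---|---|
| starting material | 0.80 M | 0.80 M | 0.80 M | 0.80 M | 0.80 M | 0.80 M | 0.80 M |
| coupling partner | 1.1 equiv | 1.1 equiv | 1.10 equiv | 1.10 equiv | 1.10 equiv | 1.10 equiv | 1.10 equiv |
| free catalyst | 5.3 mol% | 17 mol% | 25 mol% | 6 mol% | 13 mol% | 20 mol% | 8 mol% |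
| remark | run made earlier | run made earlier |  |  |  |  |  |
| time |  |  | 20 min | 20 min | 20 min | 20 min | 20 min |

| run | time / min | product / % | starting material / % |
|---|---|---|---|
| summer | 1.33 | 0.6 | 100.9 |
| summer | 4.00 | 2.7 | 98.9 |
| summer | 6.00 | 4.9 | 95.5 |
| summer | 10.0 | 8.2 | 93.5 |
| summer | 15.0 | 8.2 | 88.5 |
| midnight | 3.00 | 4.0 | 93.8 |
| midnight | 6.00 | 10.0 | 87.1 |
| midnight | 8.00 | 17.5 | 81.7 |
| midnight | 12.0 | 25.8 | 72.7 |
| midnight | 15.0 | 32.5 | 65.6 |

(readings scatter by 1 percentage point)



* the flasks by amount of product, in percent of the starting material charged, highest first, at 20 min (Wednesday's / Sunday's / Friday's / Thursday's / Monday's)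
* the same order at 80 min (Wednesday's / Sunday's / Friday's / Thursday's / Monday's)
* the amount of product, in percent of the starting material charged of the flask you put first, at 20 min
* the amount of product, in percent of the starting material charged of the flask you put last, at 20 min

Turn the catalyst first. By hand, if each catalyst does the same work, midnight's loading, 3.21 times summer's, should use up starting material that many times faster. The runs come close: by 15.0 min summer has lost 11.5% and midnight 34.4%, a factor of 2.99.

So count the work per catalyst. Midnight gives 0.127 /min at 15.0 min for the fraction of the charge turned into product per minute, per fraction of catalyst charged: the turnover rate, usually called turnover frequency. Summer's product readings are smaller, so a scatter of 1 percentage point weighs more on them, and you take midnight's figure.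

Now turn the time. By hand, product should grow in step with the minutes while the turnover rate holds. In midnight it reads 0.129 /min at 8.00 min and 0.127 /min at 15.0 min, so these readings show no bend within their scatter of 1 point.

Multiply the turnover rate by loading and time. Wednesday's comes to 63.7% and Sunday's to 15.3%, so the order at 20 min follows the loading. At 80 min the line asks 255% of Wednesday's, past the whole charge, so for Wednesday's the line gives no figure at that time. You keep the same order at 80 min, since midnight stands ahead of summer in the readings up to 15.0 min.

The forecast gave Wednesday's > Thursday's > Friday's > Monday's > Sunday's at 20 min and Wednesday's > Thursday's > Friday's > Monday's > Sunday's at 80 min, with 61% on top at 20 min, below your 63.7%, and 15% last, and said “The order should stay the same”.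

The simulation gives Wednesday's > Thursday's > Friday's > Monday's > Sunday's at 20 min and Wednesday's > Thursday's > Friday's > Monday's > Sunday's at 80 min, with 58.0% on top and 16.7% last.

    coupling partner + free catalyst ⇌ catalyst intermediate A (K = 1.40 /M, k = 0.0175 /M/s)
    catalyst intermediate A → by-product + catalyst intermediate B (k = 0.711 /s)
    catalyst intermediate B ⇌ catalyst intermediate C (K = 1.10, k = 0.00398 /s)
    starting material + catalyst intermediate C ⇌ catalyst intermediate D (K = 0.890 /M, k = 0.254 /M/s)
    catalyst intermediate D → free catalyst + product (k = 0.0911 /s)
    starting material + catalyst intermediate A ⇌ idle complex, settled at all times (K = 2.10 /M)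
    coupling partner → decomposed reagent (k = 3.97 × 10⁻⁴ /s)

Wednesday's turnover rate comes out at 0.116 /min, below midnight's. Part of that shortfall is catalyst intermediate D falling back to starting material and catalyst intermediate C: without this step Wednesday's reaches 63.5%, and the hour of the reading acts together with it, since Wednesday's stands at 84.1% at 200 min. For the neighbour of Wednesday's charged with 15 mol%, the turnover rate gives 38.1% at 20 min; the simulation gives 38.6%.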